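The numbers in the tables are calculated for an exercise.

Set the alpha run against the epsilon run, which is this same flask followed so far: target in the alpha run sinks to 1.3 % by 5.00 h, but the epsilon run still reads 12.0 % at 2.50 h.

| flask | substrate | first nucleophile | second nucleophile | protic impurity | remark | time |
|---|---|---|---|---|---|---|
| epsilon | 0.050 M | 0.15 M | 0.0525 M | 0.010 M | the very flask that is asked about, followed so far |  |
| alpha | 0.034 M | 0.15 M | 0.0525 M | 0.010 M | run made earlier |  |
| flask | 0.050 M | 0.150 M | 0.0525 M | 0.0100 M |  | 5.0 h |

| run | time / h | target / % |
|---|---|---|
| epsilon | 0.0417 | 20.8 |
| epsilon | 0.167 | 36.5 |
| epsilon | 0.667 | 23.1 |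
| epsilon | 2.50 | 12.0 |
| alpha | 0.0500 | 22.3 |
| alpha | 0.250 | 33.0 |
| alpha | 1.00 | 10.8 |
| alpha | 5.00 | 1.3 |

(standard deviation of a reading: 0.5 percentage points)

* when, up to 5.0 h, the flask holds most target
* the amount of target, in percent of the substrate charged, at that time



Take the fast step as settled, supposing that second nucleophile meets protic impurity first, one for one, and reckon with what that leaves free. Call the free second nucleophile per substrate charged the capture number, 0.850 for this flask, and suppose each free share removes one share of target. The alpha run has 1.25, higher and above one, so its target should fade towards zero. In this flask free second nucleophile is the limiting reagent against substrate, so on this supposition a tail of 15.0 % of target should stay. Test whether one number is enough. The epsilon reading at 2.50 h already lies 3 percentage points below that tail, against a scatter of 0.5 points, and the number gives no peak height. Still, the tail stands lower than the highest epsilon reading, so expect no late rise and commit to a maximum near 0.167 h, a little above 36.5 %.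

The forecast says 0.2 h and 37.5 %: “I see no reason for a late rise, so the maximum stays early”.

The flask peaks at 0.174 h with 37.1 %.

    substrate → intermediate (k = 0.00433 /s)
    first nucleophile + intermediate ⇌ target (K = 170 /M, k = 0.250 /M/s)
    second nucleophile + intermediate → other capture product (k = 0.950 /M/s)
    second nucleophile + protic impurity → quenched reagent (k = 1.53 /M/s)
    substrate + intermediate → side product (k = 0.0826 /M/s)

At 5.00 h this flask holds 84.5 % of other capture product, level with its capture number, while 0.47 % of the charged second nucleophile remains; target at 8.97 %, side product at 6.17 % and intermediate at 0.360 % share the rest of the substrate charged. A neighbouring flask charged with 0.340 equiv of protic impurity to substrate has a capture number of 0.710, and it ends with 71.0 % of other capture product, level with that number, beside 21.4 % of target and 6.75 % of side product, after a best of 41.4 % target.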